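**Retrosynthetic overview**

- Target ⇐ desilylation, cross-metathesis (CH3 → CH2OAc on the C3 propenyl group) and O7-aroylation of the carbinol (7S)-7-hydroxy-7-methyl-3-propenyl-6H-isochromene-6,8(7H)-dione.
- Carbinol ⇐ closure of the carbocycle C4a–C5–C6–C7–C8–C8a at C5–C6: a one-carbon unit (C5) is inserted at C4a of a 3-acyl-4H-pyran-4-thione and acylated by the C6 carbonyl of a lactate-derived 1,3-dioxolan-4-one, with loss of N2, sulfur and pivalaldehyde.
- Enabling feature: C5 is the exocyclic carbon of a 4-alkylidene-4H-pyran (C5=C4a–C4=C3–O2), that is, the carbon of a pyrylium anhydrobase, so a CH2 group on C4a is a carbon nucleophile; and C6(=O)–C7(OH)(CH3) is a lactic acid unit whose carboxyl can be held as an activated acetal ester.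
- Thione ⇐ C7–C8 bond by anti-selective acylation of the lithium enolate of the (S)-lactic acid/pivalaldehyde acetal with a 4-oxo-4H-pyran-3-carbonyl chloride (sets C7); pyranone ⇐ acylation and cyclocondensation of the enaminone of ethyl acetoacetate with (E)-crotonyl chloride.
- Ring order: pyran ring (step 1), temporary dioxolanone (step 3), carbocycle last (step 6); the orsellinate arene is bought and attached afterwards.

Key step: step 6

Remark on the chemistry: atom numbers are those of the isochromene core (O2, C1, C3, C4, C4a, C5 to C8, C8a); the single stereocenter C7 is S (CIP order O > C8 > C6 > CH3); compound 1 is used as the commercial E/Z mixture and diazomethane as a freshly distilled ethereal solution.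

Step 1
Reactants: 1 ethyl 2-[(dimethylamino)methylidene]-3-oxobutanoate; 2 (2E)-but-2-enoyl chloride
Product: 4 ethyl 4-oxo-6-[(1E)-prop-1-en-1-yl]-4H-pyran-3-carboxylate, via enaminodiketone 3 (not isolated)
Conditions: LiN(SiMe3)2 (2.2 equiv), THF, −78 °C; then 2, −78 → −20 °C; then 3 M HCl, rt
Reagents that add atoms: none
Why: Kinetic deprotonation of the acetyl CH3 of the vinylogous amide and Claisen-type C-acylation by the acid chloride should give 3, whose enol oxygen then displaces dimethylamine in acid (addition–elimination cyclocondensation) to close the 4-pyranone ring with the E alkene untouched.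

Step 2
Reactants: 4 ethyl 4-oxo-6-[(1E)-prop-1-en-1-yl]-4H-pyran-3-carboxylate
Product: 5 4-oxo-6-[(1E)-prop-1-en-1-yl]-4H-pyran-3-carboxylic acid
Conditions: 6 M HCl, AcOH, 70 °C
Reagents that add atoms: water, O
Why: Acid-catalysed ester hydrolysis should free the acid without the ring opening that hydroxide would cause at the position next to the ring oxygen.

Step 3
Reactants: 6 (S)-lactic acid; 7 pivalaldehyde
Product: 8 (2S,5S)-2-tert-butyl-5-methyl-1,3-dioxolan-4-one
Conditions: TsOH·H2O (cat.), H2SO4 (cat.), pentane, reflux, Dean–Stark; crystallization from pentane at −78 °C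
Reagents that add atoms: none
Why: Acid-catalysed acetalization under thermodynamic control should favour the cis acetal, in which the new acetal center is set relative to the lactate center and which is obtained pure by crystallization.

Step 4
Reactants: 5 4-oxo-6-[(1E)-prop-1-en-1-yl]-4H-pyran-3-carboxylic acid; 8 (2S,5S)-2-tert-butyl-5-methyl-1,3-dioxolan-4-one
Product: 10 (2S,5R)-2-tert-butyl-5-methyl-5-{4-oxo-6-[(1E)-prop-1-en-1-yl]-4H-pyran-3-carbonyl}-1,3-dioxolan-4-one, via acid chloride 9 (not isolated)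
Conditions: 5, (COCl)2, DMF (cat.), CH2Cl2, 0 °C → rt, evaporate; separately 8, LiN(iPr)2, THF, −78 °C; then 9 in THF, −78 °C
Reagents that add atoms: none
Why: Claisen-type C-acylation of the lithium enolate by an acid chloride that has no acidic hydrogen should occur anti to the tert-butyl group of the acetal (self-regeneration of the lactate stereocenter), so that the acyl group takes the place of the former hydrogen and the future C7 is set as S.

Step 5
Reactants: 10 (2S,5R)-2-tert-butyl-5-methyl-5-{4-oxo-6-[(1E)-prop-1-en-1-yl]-4H-pyran-3-carbonyl}-1,3-dioxolan-4-one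
Product: 11 (2S,5R)-2-tert-butyl-5-methyl-5-{6-[(1E)-prop-1-en-1-yl]-4-sulfanylidene-4H-pyran-3-carbonyl}-1,3-dioxolan-4-one
Conditions: Lawesson's reagent (0.55 equiv), toluene, 80 °C
Reagents that add atoms: Lawesson's reagent, COc1ccc(cc1)P1(=S)SP(=S)(S1)c1ccc(OC)cc1
Why: Thionation with Lawesson's reagent should be fastest at the most electron-rich carbonyl, the doubly vinylogous ester C=O of the 4-pyranone, while the neopentyl-type ketone and the acetal ester react more slowly.

Step 6
Reactants: 11 (2S,5R)-2-tert-butyl-5-methyl-5-{6-[(1E)-prop-1-en-1-yl]-4-sulfanylidene-4H-pyran-3-carbonyl}-1,3-dioxolan-4-one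
Product: 15 (7S)-7-hydroxy-7-methyl-3-[(1E)-prop-1-en-1-yl]-6H-isochromene-6,8(7H)-dione, via thiadiazoline 12 (not isolated), via thiirane 13 (not isolated), via methylenepyran 14 (not isolated)
Conditions: CH2N2 (1.05 equiv, Et2O), THF, −78 °C; then PPh3 (1.2 equiv), −78 °C → rt, then 40 °C
Reagents that add atoms: diazomethane, C=[N+]=[N-]
Why: Proposed new method: diazomethane should add to the C4a=S bond, the only thiocarbonyl and by far the best dipolarophile of 11, to give 12, which loses N2 to a thiocarbonyl S-methylide that closes to thiirane 13; PPh3 then removes sulfur and leaves 14, the anhydrobase of a 4-methylpyrylium ion, whose exocyclic carbon C5 is nucleophilic through the C5=C4a–C4=C3–O2 dienol ether. C5 attacks the acetal ester carbonyl C6 of the dioxolanone and closes the carbocycle by a 6-(enolendo)-exo-trig acyl substitution; collapse of the tetrahedral adduct, loss of a proton from C5 (restoring C4a=C5) and loss of pivalaldehyde from the hemiacetal give the C6 ketone and the free C7 hydroxyl. The closest known reactions are the twofold-extrusion (Barton–Kellogg type) methylenation of thioketones with diazomethane and a phosphine, and the C-acylation of pyrylium anhydrobases by acyl chlorides and anhydrides; new are their combination in one flask and the acetal ester as acyl donor. No stereocenter is formed: C7 is quaternary and is carried over from 10, and the spiro carbon of 12 and 13 and the tetrahedral C6 are only transient. The step needs the new carbon at C4a and not at C1 (the site a free carbon nucleophile would choose in a 3-acyl-4-pyranone), which is secured because the carbon enters through sulfur; it also needs acylation at C6 only, which is secured because attack on C8 would give a four-membered ring and closure of the ylide onto C1 would require a bridgehead alkene.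

Step 7
Reactants: 16 orsellinic acid
Product: 18 2,4-bis[(tert-butyldimethylsilyl)oxy]-6-methylbenzoic acid, via silyl ester 17 (not isolated)
Conditions: TBSCl (3.3 equiv), imidazole, DMF, rt; then AcOH, THF/H2O, rt
Reagents that add atoms: tert-butyldimethylsilyl chloride, CC(C)(C)[Si](C)(C)Cl
Why: Exhaustive silylation followed by selective hydrolysis of the far more labile silyl ester should leave both phenols protected and the acid free.

Step 8
Reactants: 15 (7S)-7-hydroxy-7-methyl-3-[(1E)-prop-1-en-1-yl]-6H-isochromene-6,8(7H)-dione; 18 2,4-bis[(tert-butyldimethylsilyl)oxy]-6-methylbenzoic acid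
Product: 20 (7S)-7-methyl-6,8-dioxo-3-[(1E)-prop-1-en-1-yl]-7,8-dihydro-6H-isochromen-7-yl 2,4-bis[(tert-butyldimethylsilyl)oxy]-6-methylbenzoate, via aroyl chloride 19 (not isolated)
Conditions: 18, 1-chloro-N,N,2-trimethylprop-1-en-1-amine, CH2Cl2, 0 °C → rt; then 15, Et3N, DMAP, CH2Cl2, 40 °C
Reagents that add atoms: none
Why: DMAP-catalysed acyl transfer from an electron-rich aroyl chloride made under neutral conditions should esterify the tertiary C7 carbinol, which has no alternative reaction path under these mild basic conditions, and the C7 configuration is not touched.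

Step 9
Reactants: 20 (7S)-7-methyl-6,8-dioxo-3-[(1E)-prop-1-en-1-yl]-7,8-dihydro-6H-isochromen-7-yl 2,4-bis[(tert-butyldimethylsilyl)oxy]-6-methylbenzoate; 21 (2Z)-but-2-ene-1,4-diyl diacetate
Product: 22 (7S)-3-[(1E)-3-(acetyloxy)prop-1-en-1-yl]-7-methyl-6,8-dioxo-7,8-dihydro-6H-isochromen-7-yl 2,4-bis[(tert-butyldimethylsilyl)oxy]-6-methylbenzoate
Conditions: second-generation Hoveyda–Grubbs catalyst RuCl2(=CH-C6H4-2-OiPr)(H2IMes) (5 mol %), 21 (5 equiv), CH2Cl2, 40 °C
Reagents that add atoms: none
Why: Olefin cross-metathesis should exchange the terminal CH3CH= unit of the propenyl group for AcOCH2CH= at the only unhindered, non-enol-ether alkene, and the conjugated product should form mainly as the E isomer under thermodynamic control.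

Step 10
Reactants: 22 (7S)-3-[(1E)-3-(acetyloxy)prop-1-en-1-yl]-7-methyl-6,8-dioxo-7,8-dihydro-6H-isochromen-7-yl 2,4-bis[(tert-butyldimethylsilyl)oxy]-6-methylbenzoate
Product: 23 (7S)-3-[(1E)-3-(acetyloxy)prop-1-en-1-yl]-7-methyl-6,8-dioxo-7,8-dihydro-6H-isochromen-7-yl 2,4-dihydroxy-6-methylbenzoate
Conditions: HF·pyridine, THF, 0 °C → rt
Reagents that add atoms: none
Why: Fluoride-mediated cleavage of the two aryl silyl ethers under weakly acidic, amine-nucleophile-free conditions should spare the allylic acetate, the hindered benzoate and the pyran ring.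

**Compound list**

1 | ethyl 2-[(dimethylamino)methylidene]-3-oxobutanoate (commercial E/Z mixture) | CCOC(=O)C(=CN(C)C)C(C)=O | starting material
2 | (2E)-but-2-enoyl chloride | C/C=C/C(Cl)=O | starting material
3 | ethyl (6E)-2-[(dimethylamino)methylidene]-3,5-dioxooct-6-enoate (not isolated) | CCOC(=O)C(=CN(C)C)C(=O)CC(=O)/C=C/C | intermediate
4 | ethyl 4-oxo-6-[(1E)-prop-1-en-1-yl]-4H-pyran-3-carboxylate | CCOC(=O)C1=COC(/C=C/C)=CC1=O | intermediate
5 | 4-oxo-6-[(1E)-prop-1-en-1-yl]-4H-pyran-3-carboxylic acid | OC(=O)C1=COC(/C=C/C)=CC1=O | intermediate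
6 | (S)-lactic acid | C[C@H](O)C(=O)O | starting material
7 | pivalaldehyde | CC(C)(C)C=O | starting material
8 | (2S,5S)-2-tert-butyl-5-methyl-1,3-dioxolan-4-one (cis) | C[C@@H]1O[C@H](C(C)(C)C)OC1=O | intermediate
9 | 4-oxo-6-[(1E)-prop-1-en-1-yl]-4H-pyran-3-carbonyl chloride (not isolated) | ClC(=O)C1=COC(/C=C/C)=CC1=O | intermediate
10 | (2S,5R)-2-tert-butyl-5-methyl-5-{4-oxo-6-[(1E)-prop-1-en-1-yl]-4H-pyran-3-carbonyl}-1,3-dioxolan-4-one | C[C@]1(C(=O)C2=COC(/C=C/C)=CC2=O)O[C@H](C(C)(C)C)OC1=O | intermediate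
11 | (2S,5R)-2-tert-butyl-5-methyl-5-{6-[(1E)-prop-1-en-1-yl]-4-sulfanylidene-4H-pyran-3-carbonyl}-1,3-dioxolan-4-one | C[C@]1(C(=O)C2=COC(/C=C/C)=CC2=S)O[C@H](C(C)(C)C)OC1=O | intermediate
12 | adduct of 11 in which pyran C-4 is the spiro carbon of a 2,5-dihydro-1,3,4-thiadiazole ring (both spiro epimers, not isolated) | C[C@]1(C(=O)C2=COC(/C=C/C)=CC23SCN=N3)O[C@H](C(C)(C)C)OC1=O | intermediate
13 | analogue of 11 in which pyran C-4 is the spiro carbon of a thiirane ring (both spiro epimers, not isolated) | C[C@]1(C(=O)C2=COC(/C=C/C)=CC23CS3)O[C@H](C(C)(C)C)OC1=O | intermediate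
14 | (2S,5R)-2-tert-butyl-5-methyl-5-{4-methylidene-6-[(1E)-prop-1-en-1-yl]-4H-pyran-3-carbonyl}-1,3-dioxolan-4-one (not isolated) | C[C@]1(C(=O)C2=COC(/C=C/C)=CC2=C)O[C@H](C(C)(C)C)OC1=O | intermediate
15 | (7S)-7-hydroxy-7-methyl-3-[(1E)-prop-1-en-1-yl]-6H-isochromene-6,8(7H)-dione | C/C=C/C1=CC2=CC(=O)[C@](C)(O)C(=O)C2=CO1 | intermediate
16 | orsellinic acid (2,4-dihydroxy-6-methylbenzoic acid) | Cc1cc(O)cc(O)c1C(=O)O | starting material
17 | tert-butyldimethylsilyl 2,4-bis[(tert-butyldimethylsilyl)oxy]-6-methylbenzoate (not isolated) | Cc1cc(O[Si](C)(C)C(C)(C)C)cc(O[Si](C)(C)C(C)(C)C)c1C(=O)O[Si](C)(C)C(C)(C)C | intermediate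
18 | 2,4-bis[(tert-butyldimethylsilyl)oxy]-6-methylbenzoic acid | Cc1cc(O[Si](C)(C)C(C)(C)C)cc(O[Si](C)(C)C(C)(C)C)c1C(=O)O | intermediate
19 | 2,4-bis[(tert-butyldimethylsilyl)oxy]-6-methylbenzoyl chloride (not isolated) | Cc1cc(O[Si](C)(C)C(C)(C)C)cc(O[Si](C)(C)C(C)(C)C)c1C(Cl)=O | intermediate
20 | (7S)-7-methyl-6,8-dioxo-3-[(1E)-prop-1-en-1-yl]-7,8-dihydro-6H-isochromen-7-yl 2,4-bis[(tert-butyldimethylsilyl)oxy]-6-methylbenzoate | C/C=C/C1=CC2=CC(=O)[C@](C)(OC(=O)c3c(C)cc(O[Si](C)(C)C(C)(C)C)cc3O[Si](C)(C)C(C)(C)C)C(=O)C2=CO1 | intermediate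
21 | (2Z)-but-2-ene-1,4-diyl diacetate | CC(=O)OC/C=C\COC(C)=O | starting material
22 | (7S)-3-[(1E)-3-(acetyloxy)prop-1-en-1-yl]-7-methyl-6,8-dioxo-7,8-dihydro-6H-isochromen-7-yl 2,4-bis[(tert-butyldimethylsilyl)oxy]-6-methylbenzoate | CC(=O)OC/C=C/C1=CC2=CC(=O)[C@](C)(OC(=O)c3c(C)cc(O[Si](C)(C)C(C)(C)C)cc3O[Si](C)(C)C(C)(C)C)C(=O)C2=CO1 | intermediate
23 | (7S)-3-[(1E)-3-(acetyloxy)prop-1-en-1-yl]-7-methyl-6,8-dioxo-7,8-dihydro-6H-isochromen-7-yl 2,4-dihydroxy-6-methylbenzoate (CNP0194405.1) | CC(=O)OC/C=C/C1=CC2=CC(=O)[C@](C)(OC(=O)c3c(C)cc(O)cc3O)C(=O)C2=CO1 | target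

**Route summary**

Total step count: 10. Longest linear sequence: 8 steps (steps 1, 2, 4, 5, 6, 8, 9, 10).

**Steps most likely to fail**

1. Step 6 (Proposed new method). What may go wrong:
   - The cycloaddition of diazomethane to the push–pull thione may be slow or unselective.
   - The thiirane or the ylide may be captured by the neighbouring carbonyl groups before sulfur is removed.
   - The anhydrobase may oligomerize because the acetal ester is not electrophilic enough.

   Fallback (known chemistry, reversed polarity of the same ring closure; sets out from 2 and 7, comes back at 15). Commercial (E)-4-methoxybut-3-en-2-one is α-iodinated (I2, pyridine, CH2Cl2) to (3Z)-3-iodo-4-methoxybut-3-en-2-one F1. Its lithium enolate (LiN(SiMe3)2, THF, −78 °C) is acylated with 2 and cyclized with TFA to 5-iodo-2-[(1E)-prop-1-en-1-yl]-4H-pyran-4-one F2. Lawesson's reagent converts F2 into 5-iodo-2-[(1E)-prop-1-en-1-yl]-4H-pyran-4-thione F3. Commercial (R)-lactic acid and 7 give (2R,5R)-2-tert-butyl-5-methyl-1,3-dioxolan-4-one F4 as in step 3. Its enolate (LiN(iPr)2, THF, −78 °C) is acylated anti to the tert-butyl group with chloroacetyl chloride to (2R,5S)-2-tert-butyl-5-(chloroacetyl)-5-methyl-1,3-dioxolan-4-one F5. S-alkylation of F3 with F5 (NaI cat., MeCN) and Eschenmoser sulfide contraction in the same flask (Et3N, PPh3) give (2R,5S)-2-tert-butyl-5-({3-iodo-6-[(1E)-prop-1-en-1-yl]-4H-pyran-4-ylidene}acetyl)-5-methyl-1,3-dioxolan-4-one F6. Here the acetal ester carbonyl is C8 and the iodine sits on C8a. Iodine–magnesium exchange (iPrMgCl·LiCl, THF, −40 °C) and intramolecular acyl substitution at C8 (Parham-type cyclization) then close the same ring and give 15 after loss of pivalaldehyde.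

2. Step 4. What may go wrong: conjugate addition of the enolate to the position next to the ring oxygen of the 3-acylpyranone, or O-acylation, may compete with C-acylation.

   Fallback (aldol then oxidation; sets out from 5 through 9, comes back at 10). The acid chloride 9 is reduced with LiAlH(OtBu)3 (THF, −78 °C) to 4-oxo-6-[(1E)-prop-1-en-1-yl]-4H-pyran-3-carbaldehyde F7. The lithium enolate of 8 adds to it anti to the tert-butyl group, an aldol addition to the far more reactive formyl group, to give (2S,5R)-2-tert-butyl-5-(hydroxy{4-oxo-6-[(1E)-prop-1-en-1-yl]-4H-pyran-3-yl}methyl)-5-methyl-1,3-dioxolan-4-one F8. Dess–Martin periodinane oxidizes F8 to 10.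

3. Step 9. What may go wrong: the catalyst may be deactivated by the dienyl enol ether array, conversion may stay incomplete, or E selectivity may be low.

   Fallback (allylic oxidation in place of metathesis; sets out from 20, comes back at 22). SeO2 (cat.) with t-BuOOH in CH2Cl2 oxidizes the only allylic CH3 to (7S)-3-[(1E)-3-hydroxyprop-1-en-1-yl]-7-methyl-6,8-dioxo-7,8-dihydro-6H-isochromen-7-yl 2,4-bis[(tert-butyldimethylsilyl)oxy]-6-methylbenzoate F9. Acetylation with Ac2O and pyridine gives 22.

Further compounds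
F1 | step 6 | (3Z)-3-iodo-4-methoxybut-3-en-2-one | CO/C=C(\I)C(C)=O
F2 | step 6 | 5-iodo-2-[(1E)-prop-1-en-1-yl]-4H-pyran-4-one | C/C=C/C1=CC(=O)C(I)=CO1
F3 | step 6 | 5-iodo-2-[(1E)-prop-1-en-1-yl]-4H-pyran-4-thione | C/C=C/C1=CC(=S)C(I)=CO1
F4 | step 6 | (2R,5R)-2-tert-butyl-5-methyl-1,3-dioxolan-4-one | C[C@H]1O[C@@H](C(C)(C)C)OC1=O
F5 | step 6 | (2R,5S)-2-tert-butyl-5-(chloroacetyl)-5-methyl-1,3-dioxolan-4-one | C[C@@]1(C(=O)CCl)O[C@@H](C(C)(C)C)OC1=O
F6 | step 6 | (2R,5S)-2-tert-butyl-5-({3-iodo-6-[(1E)-prop-1-en-1-yl]-4H-pyran-4-ylidene}acetyl)-5-methyl-1,3-dioxolan-4-one (exocyclic alkene geometry not fixed) | C/C=C/C1=CC(=CC(=O)[C@]2(C)O[C@@H](C(C)(C)C)OC2=O)C(I)=CO1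
F7 | step 4 | 4-oxo-6-[(1E)-prop-1-en-1-yl]-4H-pyran-3-carbaldehyde | O=CC1=COC(/C=C/C)=CC1=O
F8 | step 4 | (2S,5R)-2-tert-butyl-5-(hydroxy{4-oxo-6-[(1E)-prop-1-en-1-yl]-4H-pyran-3-yl}methyl)-5-methyl-1,3-dioxolan-4-one (both carbinol epimers) | C[C@]1(C(O)C2=COC(/C=C/C)=CC2=O)O[C@H](C(C)(C)C)OC1=O
F9 | step 9 | (7S)-3-[(1E)-3-hydroxyprop-1-en-1-yl]-7-methyl-6,8-dioxo-7,8-dihydro-6H-isochromen-7-yl 2,4-bis[(tert-butyldimethylsilyl)oxy]-6-methylbenzoate | OC/C=C/C1=CC2=CC(=O)[C@](C)(OC(=O)c3c(C)cc(O[Si](C)(C)C(C)(C)C)cc3O[Si](C)(C)C(C)(C)C)C(=O)C2=CO1
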